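## Retrosynthetic overview

1. Target 34 ⇐ desilylation, chromate [3,3] oxidative transposition of a C7 tertiary allylic alcohol, acetylation and ester reduction of trienoate 30; 30 ⇐ ester aldol/E1cB of spiro ester 20 with dienal 26 (three steps from sulcatone).
2. 20 ⇐ hydroxy ester 18 (SeO2 ene/[2,3] oxidation at C7, silylation); the cyclopentane (second and last ring formed) ⇐ SmI2 ketyl–enoate cyclisation of aldehyde 17.
3. 17 ⇐ aldehyde 10 by hydroboration, hydroxyl-directed epoxidation/hydride opening (C10–OH), oxidation and Wittig extension.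
4. 10 (quaternary spiro carbon C11) ⇐ Claisen rearrangement of allyl dienyl ether 9 ⇐ Wittig on alkylated (S)-carvone 4; the cyclohexane ring is bought with carvone, whose stereocentre relays all others.

Assumption: the target is taken as drawn, i.e. (6R,10S,11S,14S,26S; 2Z,15E,17E) in iridal numbering. Locants in the explanations are those of the target for every intermediate (C6 = CH with the hydroxypropyl chain, C7 = enal ring carbon, C10 = methyl carbinol, C11 = spiro carbon, C12/C13 = cyclopentane CH2, C14 = cyclopentane CH with the side chain, C26 = cyclopentane CHOH, C27 = CH2OAc). TBS = tert-butyldimethylsilyl, TES = triethylsilyl, Sia = 3-methylbutan-2-yl.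

## Route

Step 1
Reactants: 1 (S)-(+)-carvone; 2 tert-butyl(3-iodopropoxy)dimethylsilane
Product: 4 (5S,6R)-6-[3-(TBSO)propyl]carvone, via lithium dienolate 3 (not isolated)
Conditions: LiN(i-Pr)2, THF, −78 °C; then 2, DMPU, −78 → −20 °C
Reagents that add atoms: none
Why: Kinetic deprotonation gives the cross-conjugated lithium enolate, whose SN2 alkylation by the primary iodide (enolate alkylation) occurs anti to the isopropenyl group on the neighbouring carbon C7, setting C6 from the bought stereocentre.

Step 2
Reactants: 5 allyl chloromethyl ether; 6 triphenylphosphine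
Product: 7 (allyloxymethyl)triphenylphosphonium chloride
Conditions: toluene, 60 °C
Reagents that add atoms: none
Why: Quaternisation of the phosphine by the reactive α-chloro ether (SN2) gives the Wittig salt.

Step 3
Reactants: 4 alkylated carvone; 7 phosphonium salt
Product: 9 allyl dienyl ether (E/Z mixture at the enol ether), via phosphorus ylide 8 (not isolated)
Conditions: 7 (2.5 equiv), KN(SiMe3)2, THF, 0 °C; then 4, 0 → 40 °C
Reagents that add atoms: none
Why: Wittig olefination of the enone carbonyl with the non-stabilised alkoxymethylene ylide gives the allyl vinyl ether needed for rearrangement; the enol-ether geometry is irrelevant and C6, if epimerised by base, returns to the favoured trans form.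

Step 4
Reactants: 9 allyl dienyl ether
Product: 10 (1R,5S,6R)-1-allyl-6-[3-(TBSO)propyl]-2-methyl-5-(prop-1-en-2-yl)cyclohex-2-ene-1-carbaldehyde
Conditions: xylenes, 2,6-di-tert-butyl-4-methylphenol (cat.), 130 °C, sealed tube
Reagents that add atoms: none
Why: Claisen rearrangement ([3,3]-sigmatropic, chair transition state) forms the C11–C12 bond and the quaternary centre, the allyl terminus adding to the ring face opposite the adjacent C6 side chain (A(1,3) strain model), so CHO ends cis and allyl trans to that chain.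

Step 5
Reactants: 10 quaternary aldehyde
Product: 12 diol (C26 CH2OH and 3-hydroxypropyl on C11), via organoborane 11 (not isolated)
Conditions: Sia2BH (3.2 equiv), THF, 0 → 25 °C; then NaOH, H2O2, 0 °C
Reagents that add atoms: hydrogen peroxide, OO
Why: The hindered dialkylborane reduces the aldehyde and hydroborates only the monosubstituted alkene anti-Markovnikov (hydroboration–oxidation); the trisubstituted ring alkene and the 1,1-disubstituted isopropenyl group react far more slowly.

Step 6
Reactants: 12 diol
Product: 13 epoxy diol (C9–C10 epoxide cis to the C26 CH2OH)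
Conditions: VO(acac)2 (5 mol %), t-BuOOH, CH2Cl2, 0 → 25 °C
Reagents that add atoms: tert-butyl hydroperoxide, CC(C)(C)OO
Why: Hydroxyl-directed epoxidation: the vanadium alkoxide of the homoallylic CH2OH delivers oxygen to the ring alkene on its own face, so the future C10–O bond is cis to C26; the other alkenes are not directed and stay intact.

Step 7
Reactants: 13 epoxy diol
Product: 14 triol (tertiary C10–OH, two primary OH)
Conditions: LiEt3BH, THF, 0 → 40 °C; aqueous work-up
Reagents that add atoms: none
Why: SN2 hydride opening of the trisubstituted epoxide at the less hindered secondary carbon C9 leaves the tertiary C–O bond untouched, so the C10 carbinol keeps the epoxide configuration.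

Step 8
Reactants: 14 triol
Product: 16 hydroxy dialdehyde, via bis(alkoxysulfonium) salt 15 (not isolated)
Conditions: (COCl)2, DMSO, CH2Cl2, −78 °C; then Et3N, −78 → 0 °C
Reagents that add atoms: none
Why: Swern oxidation; both primary alcohols are activated before base is added, which prevents lactol formation and over-oxidation, and the tertiary alcohol cannot be oxidised.

Step 9
Reactants: 16 hydroxy dialdehyde
Product: 17 (E)-enoate aldehyde
Conditions: Ph3P=CHCO2Me (1.1 equiv), CH2Cl2, 0 → 25 °C
Reagents that add atoms: methyl (triphenylphosphoranylidene)acetate, COC(=O)C=P(c1ccccc1)(c1ccccc1)c1ccccc1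
Why: Wittig reaction of the stabilised ylide is E-selective and chemoselective for the unhindered C14 aldehyde over the neopentyl aldehyde on the quaternary carbon.

Step 10
Reactants: 17 enoate aldehyde
Product: 18 spiro[4.5]decane hydroxy ester (C26–OH syn to C10–OH, CH2CO2Me trans to C26–OH)
Conditions: SmI2 (2.5 equiv, THF solution), MeOH, THF, −78 → −20 °C
Reagents that add atoms: none
Why: Ketyl–olefin radical cyclisation (5-exo-trig): trivalent samarium bridges the ketyl oxygen and the C10 hydroxyl, so the new C26–O bond is syn to C10–OH, and the enoate adds anti to the O–Sm group, giving the trans 2-(methoxycarbonylmethyl)cyclopentanol (C26 and C14 set).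

Step 11
Reactants: 18 spiro hydroxy ester
Product: 19 C7 tertiary allylic alcohol (isopropenyl retained; C7 epimers)
Conditions: SeO2 (0.5 equiv), t-BuOOH (3 equiv), CH2Cl2, 25 °C
Reagents that add atoms: selenium dioxide, O=[Se]=O; tert-butyl hydroperoxide, CC(C)(C)OO
Why: Allylic oxidation by SeO2 (ene reaction at the terminal CH2 with loss of the ring methine hydrogen, then [2,3]-sigmatropic shift) returns oxygen to C7 and regenerates the isopropenyl group, as known for limonene; the C7 configuration is irrelevant because this carbon becomes sp2 in step 20.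

Step 12
Reactants: 19 tertiary allylic alcohol
Product: 20 C26 TES ether
Conditions: Et3SiCl, imidazole, DMAP (cat.), DMF, 25 °C
Reagents that add atoms: chlorotriethylsilane, CC[Si](Cl)(CC)CC
Why: Silylation takes only the secondary hydroxyl (the two tertiary ones are inert), masking the one oxidisable alcohol before the chromium step.

Step 13
Reactants: 21 6-methylhept-5-en-2-one; 22 2,2-dimethoxyacetaldehyde (60% in water)
Product: 24 (E)-1,1-dimethoxy-8-methylnona-2,7-dien-4-one, via aldol adduct 23 (not isolated)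
Conditions: NaOH (aq), MeOH, 0 → 50 °C
Reagents that add atoms: none
Why: Crossed aldol condensation (Claisen–Schmidt) of the methyl ketone at its methyl group with the non-enolisable aldehyde; dehydration gives the E-enone.

Step 14
Reactants: 24 enone acetal
Product: 25 (E)-1,1-dimethoxy-8-methyl-4-methylenenona-2,7-diene
Conditions: Ph3PCH3Br, KOt-Bu, THF, 0 °C; then 24, 0 → 25 °C
Reagents that add atoms: methyltriphenylphosphonium bromide, C[P+](c1ccccc1)(c1ccccc1)c1ccccc1.[Br-]
Why: Wittig methylenation of the ketone carbonyl builds the 1,1-disubstituted alkene (C19=C28) without touching the acetal.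

Step 15
Reactants: 25 diene acetal
Product: 26 (E)-8-methyl-4-methylenenona-2,7-dienal
Conditions: oxalic acid (cat.), H2O, THF, 25 °C
Reagents that add atoms: water, O
Why: Mild acid hydrolysis of the allylic acetal frees the dienal; the E-alkene is retained.

Step 16
Reactants: 20 TES ether; 26 dienal
Product: 28 β-hydroxy ester (aldol adduct; mixture at the two new centres), via trilithium alkoxide-enolate 27 (not isolated)
Conditions: LiN(i-Pr)2 (3.05 equiv), THF, −78 °C; then 26, −78 °C; aq NH4Cl
Reagents that add atoms: none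
Why: Aldol addition: after deprotonation of both tertiary hydroxyls the lithium ester enolate adds 1,2 to the dienal at low temperature; the two new stereocentres are removed in step 17.

Step 17
Reactants: 28 aldol adduct
Product: 30 (E)-2-substituted trienoate, via allylic acetate 29 (not isolated)
Conditions: Ac2O, Et3N, DMAP (cat.), CH2Cl2, 0 °C; then DBU, 25 °C
Reagents that add atoms: none
Why: Acetylation of the secondary allylic hydroxyl and E1cB elimination give the more stable E isomer, with the dienyl chain trans to the ester and cis to the cyclopentyl group (C15=C16 geometry of the target).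

Step 18
Reactants: 30 trienoate
Product: 31 primary allylic alcohol (C27–OH)
Conditions: i-Bu2AlH (5 equiv), CH2Cl2, −78 °C; potassium sodium tartrate work-up
Reagents that add atoms: none
Why: 1,2-Reduction of the conjugated ester by the aluminium hydride gives the allylic alcohol; silyl ethers, tertiary alcohols and alkenes are inert.

Step 19
Reactants: 31 allylic alcohol
Product: 32 C27 acetate
Conditions: Ac2O, pyridine, CH2Cl2, 0 °C
Reagents that add atoms: acetic anhydride, CC(=O)OC(C)=O
Why: Acylation of the only primary alcohol; the two tertiary alcohols do not react under these conditions.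

Step 20
Reactants: 32 acetate
Product: 33 bis-silylated (2Z)-enal
Conditions: pyridinium chlorochromate [C5H5NH][CrO3Cl], NaOAc, 4 Å molecular sieves, CH2Cl2, 25 °C
Reagents that add atoms: pyridinium chlorochromate, [O-][Cr](=O)(=O)Cl.c1cc[nH+]cc1
Why: Babler–Dauben oxidative transposition: the chromate ester of the tertiary allylic alcohol undergoes a [3,3]-sigmatropic shift and oxidation to the enal, the formyl group expected cis to the more substituted C6 (formyl H, not methyl, faces C6; least A(1,3) strain); the C26 alcohol is protected and the C10 alcohol is tertiary.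

Step 21
Reactants: 33 bis-silylated enal
Product: 34 target CNP0204268.2
Conditions: HF·pyridine, pyridine, THF, 0 → 25 °C
Reagents that add atoms: none
Why: Fluoride-mediated desilylation removes the primary TBS and secondary TES ethers without touching the acetate, enal or triene.

## Compound list

1 | (S)-(+)-carvone, (5S)-2-methyl-5-(prop-1-en-2-yl)cyclohex-2-en-1-one | CC1=CC[C@@H](CC1=O)C(C)=C | starting material
2 | tert-butyl(3-iodopropoxy)dimethylsilane | CC(C)(C)[Si](C)(C)OCCCI | starting material
3 | lithium dienolate of 1 | CC1=CC[C@@H](C=C1O[Li])C(C)=C | intermediate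
4 | (5S,6R)-6-[3-(TBSO)propyl]-2-methyl-5-(prop-1-en-2-yl)cyclohex-2-en-1-one (chain trans to isopropenyl) | CC1=CC[C@H](C(C)=C)[C@@H](CCCO[Si](C)(C)C(C)(C)C)C1=O | intermediate
5 | allyl chloromethyl ether | C=CCOCCl | starting material
6 | triphenylphosphine | c1ccc(cc1)P(c1ccccc1)c1ccccc1 | starting material
7 | (allyloxymethyl)triphenylphosphonium chloride | C=CCOC[P+](c1ccccc1)(c1ccccc1)c1ccccc1.[Cl-] | intermediate
8 | (allyloxymethylene)triphenylphosphorane | C=CCOC=P(c1ccccc1)(c1ccccc1)c1ccccc1 | intermediate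
9 | allyl dienyl ether: 1-(allyloxymethylene) analogue of 4, ring centres unchanged, enol ether E/Z | CC1=CC[C@H](C(C)=C)[C@@H](CCCO[Si](C)(C)C(C)(C)C)C1=COCC=C | intermediate
10 | (1R,5S,6R)-1-allyl-6-[3-(TBSO)propyl]-2-methyl-5-(prop-1-en-2-yl)cyclohex-2-ene-1-carbaldehyde (CHO cis, allyl trans to the C6 chain) | CC1=CC[C@H](C(C)=C)[C@@H](CCCO[Si](C)(C)C(C)(C)C)[C@]1(C=O)CC=C | intermediate
11 | bis(disiamylboron) intermediate (C26–O–BSia2 and C14–BSia2) | CC1=CC[C@H](C(C)=C)[C@@H](CCCO[Si](C)(C)C(C)(C)C)[C@]1(COB(C(C)C(C)C)C(C)C(C)C)CCCB(C(C)C(C)C)C(C)C(C)C | intermediate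
12 | diol: C11 bears CH2OH (cis to C6 chain) and 3-hydroxypropyl (trans) | CC1=CC[C@H](C(C)=C)[C@@H](CCCO[Si](C)(C)C(C)(C)C)[C@]1(CO)CCCO | intermediate
13 | epoxy diol: C9–C10 epoxide cis to CH2OH | C[C@]12O[C@H]1C[C@H](C(C)=C)[C@@H](CCCO[Si](C)(C)C(C)(C)C)[C@]2(CO)CCCO | intermediate
14 | triol: C10 tertiary OH cis to CH2OH and to the C6 chain | C[C@]1(O)CC[C@H](C(C)=C)[C@@H](CCCO[Si](C)(C)C(C)(C)C)[C@]1(CO)CCCO | intermediate
15 | bis(alkoxydimethylsulfonium) dichloride of 14 | C[C@]1(O)CC[C@H](C(C)=C)[C@@H](CCCO[Si](C)(C)C(C)(C)C)[C@]1(CO[S+](C)C)CCCO[S+](C)C.[Cl-].[Cl-] | intermediate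
16 | hydroxy dialdehyde (C26 CHO and 3-oxopropyl on C11) | C[C@]1(O)CC[C@H](C(C)=C)[C@@H](CCCO[Si](C)(C)C(C)(C)C)[C@]1(C=O)CCC=O | intermediate
17 | methyl (E)-enoate aldehyde | C[C@]1(O)CC[C@H](C(C)=C)[C@@H](CCCO[Si](C)(C)C(C)(C)C)[C@]1(C=O)CC/C=C/C(=O)OC | intermediate
18 | spiro hydroxy ester: methyl 2-(spiro[4.5]decan-2-yl)acetate with C26–OH cis to C10–OH, CH2CO2Me trans to C26–OH, (6R,10S,11S,14S,26S) pattern of the target | COC(=O)C[C@@H]1CC[C@]2([C@H](CCCO[Si](C)(C)C(C)(C)C)[C@@H](C(C)=C)CC[C@]2(C)O)[C@H]1O | intermediate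
19 | C7 tertiary allylic alcohol of 18 (C7 epimers) | COC(=O)C[C@@H]1CC[C@]2([C@H](CCCO[Si](C)(C)C(C)(C)C)C(O)(C(C)=C)CC[C@]2(C)O)[C@H]1O | intermediate
20 | C26 TES ether of 19 | COC(=O)C[C@@H]1CC[C@]2([C@H](CCCO[Si](C)(C)C(C)(C)C)C(O)(C(C)=C)CC[C@]2(C)O)[C@H]1O[Si](CC)(CC)CC | intermediate
21 | 6-methylhept-5-en-2-one (sulcatone) | CC(=O)CCC=C(C)C | starting material
22 | 2,2-dimethoxyacetaldehyde | COC(OC)C=O | starting material
23 | 2-hydroxy-1,1-dimethoxy-8-methylnon-7-en-4-one (racemic) | COC(OC)C(O)CC(=O)CCC=C(C)C | intermediate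
24 | (E)-1,1-dimethoxy-8-methylnona-2,7-dien-4-one | COC(OC)/C=C/C(=O)CCC=C(C)C | intermediate
25 | (E)-1,1-dimethoxy-8-methyl-4-methylenenona-2,7-diene | COC(OC)/C=C/C(=C)CCC=C(C)C | intermediate
26 | (E)-8-methyl-4-methylenenona-2,7-dienal | O=C/C=C/C(=C)CCC=C(C)C | intermediate
27 | trilithium species of 20 (C7 and C10 alkoxides, ester enolate) | COC(O[Li])=C[C@@H]1CC[C@]2([C@H](CCCO[Si](C)(C)C(C)(C)C)C(O[Li])(C(C)=C)CC[C@]2(C)O[Li])[C@H]1O[Si](CC)(CC)CC | intermediate
28 | β-hydroxy ester (aldol adduct; C15, C16 and C7 unassigned) | COC(=O)C(C(O)/C=C/C(=C)CCC=C(C)C)[C@@H]1CC[C@]2([C@H](CCCO[Si](C)(C)C(C)(C)C)C(O)(C(C)=C)CC[C@]2(C)O)[C@H]1O[Si](CC)(CC)CC | intermediate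
29 | β-acetoxy ester of 28 | COC(=O)C(C(OC(C)=O)/C=C/C(=C)CCC=C(C)C)[C@@H]1CC[C@]2([C@H](CCCO[Si](C)(C)C(C)(C)C)C(O)(C(C)=C)CC[C@]2(C)O)[C@H]1O[Si](CC)(CC)CC | intermediate
30 | methyl (15E,17E)-trienoate (C27 as CO2Me) | C=C(/C=C/C=C(/C(=O)OC)[C@@H]1CC[C@]2([C@H](CCCO[Si](C)(C)C(C)(C)C)C(O)(C(C)=C)CC[C@]2(C)O)[C@H]1O[Si](CC)(CC)CC)CCC=C(C)C | intermediate
31 | C27 primary allylic alcohol | C=C(/C=C/C=C(/CO)[C@@H]1CC[C@]2([C@H](CCCO[Si](C)(C)C(C)(C)C)C(O)(C(C)=C)CC[C@]2(C)O)[C@H]1O[Si](CC)(CC)CC)CCC=C(C)C | intermediate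
32 | C27 acetate | C=C(/C=C/C=C(/COC(C)=O)[C@@H]1CC[C@]2([C@H](CCCO[Si](C)(C)C(C)(C)C)C(O)(C(C)=C)CC[C@]2(C)O)[C@H]1O[Si](CC)(CC)CC)CCC=C(C)C | intermediate
33 | (2Z)-enal with C3–OTBS and C26–OTES | C=C(/C=C/C=C(/COC(C)=O)[C@@H]1CC[C@]2([C@H](CCCO[Si](C)(C)C(C)(C)C)/C(=C(/C)C=O)CC[C@]2(C)O)[C@H]1O[Si](CC)(CC)CC)CCC=C(C)C | intermediate
34 | CNP0204268.2 | C=C(/C=C/C=C(/COC(C)=O)[C@@H]1CC[C@]2([C@H](CCCO)/C(=C(/C)C=O)CC[C@]2(C)O)[C@H]1O)CCC=C(C)C | target

## Step count and weak points

Total steps: 21. Longest linear sequence: 17 (1 → 34 through steps 1, 3–12 and 16–21).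

Step 10 (SmI2 cyclisation). The sense of induction at C26 rests on chelation to the C10 hydroxyl, and pinacol coupling or simple aldehyde reduction can compete.

Step 11 (SeO2 oxidation). Abstraction from the isopropenyl methyl instead of the hindered ring methine, or low conversion, is possible. The fallback sets out from 18 and returns at 19. Ozonolysis in methanol (O3, MeOH, −78 °C) followed by FeSO4·7H2O and TEMPO cleaves the isopropenyl group and traps the C7 radical as the alkoxyamine F1. m-CPBA converts it into the C7 ketone F2. CH2=C(CH3)MgBr with CeCl3 (THF, −78 °C) then adds to the ketone in preference to the ester and gives 19.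

Step 20 (chromium oxidative transposition). The triene and allylic acetate may not tolerate the acidic oxidant, and the Z/E ratio at the tetrasubstituted enal is not secured. The fallback sets out from 32 and returns at 33. A non-oxidative 1,3-transposition with Ph3SiOReO3 (2 mol %, Et2O, −50 → 0 °C) gives the primary allylic alcohol F3. MnO2 (CH2Cl2, 25 °C) then oxidises only this allylic alcohol to the enal 33, and any E isomer is removed by chromatography.

Further compounds
F1 | step 11 | C7 alkoxyamine (2,2,6,6-tetramethylpiperidin-1-yloxy at C7) | COC(=O)C[C@@H]1CC[C@]2([C@H](CCCO[Si](C)(C)C(C)(C)C)C(ON3C(C)(C)CCCC3(C)C)CC[C@]2(C)O)[C@H]1O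
F2 | step 11 | C7 ketone | COC(=O)C[C@@H]1CC[C@]2([C@H](CCCO[Si](C)(C)C(C)(C)C)C(=O)CC[C@]2(C)O)[C@H]1O
F3 | step 20 | primary allylic alcohol (C1–OH, C7=C2 alkene) | C=C(/C=C/C=C(/COC(C)=O)[C@@H]1CC[C@]2([C@H](CCCO[Si](C)(C)C(C)(C)C)/C(=C(/C)CO)CC[C@]2(C)O)[C@H]1O[Si](CC)(CC)CC)CCC=C(C)C
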